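The numbers in the tables are simulated with made-up constants; scatter was added.

- From 10.0 h to 20.0 h, the zeta run made product at a pace that would turn the whole charge in 41.3 h; we call this the charge time, the reciprocal rate on the straight part of a run.

| flask | left-handed substrate | right-handed substrate | gas | precatalyst | remark | time |
|---|---|---|---|---|---|---|
| zeta | 0.20 M | 0.20 M | 22 mM (held) | 13 mol% | run made earlier |  |
| eta | 0.20 M | 0.20 M | 22 mM (held) | 30 mol% | run made earlier |  |
| flask | 0.20 M | 0.20 M | 22 mM (held) | 20 mol% |  | 20 h |

| run | time / h | left-handed product / % | right-handed product / % |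
|---|---|---|---|
| zeta | 1.33 | 0 | 0.2 |
| zeta | 4.00 | 3.0 | 2.8 |
| zeta | 6.00 | 5.5 | 6.3 |
| zeta | 10.0 | 8.9 | 9.7 |
| zeta | 15.0 | 14.6 | 15.9 |
| zeta | 20.0 | 21.0 | 21.8 |
| zeta | 25.0 | 27.6 | 26.6 |
| eta | 1.33 | 0.4 | 1.3 |
| eta | 4.00 | 3.5 | 6.1 |
| eta | 6.00 | 6.6 | 8.4 |
| eta | 10.0 | 13.0 | 13.3 |
| eta | 15.0 | 20.5 | 20.2 |
| eta | 20.0 | 26.9 | 26.6 |
| eta | 25.0 | 33.8 | 33.5 |

(readings scatter by 0.5 percentage points)

- free catalyst is single-handed; left-handed substrate and right-handed substrate are mirror images of each other, charged as a racemate, each of them at the stated concentration
- the earlier runs were read with a standard deviation of 0.5 percentage points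
- at the start none of the gas is in solution
- an excess is the difference of the two amounts in percent of their sum
- an excess is below zero if the other one leads

1. excess of left-handed product over right-handed product in the product at 1.0 h
2. excess of left-handed product over right-handed product in the product at 20 h
3. part of the left-handed substrate and right-handed substrate charged together that has reacted at 20 h

- The eta run has 2.31 times the loading of the zeta run. Its charge time over the same hours is 36.8 h, shorter by a factor of 1.12.
- We assume two times in series, like resistances: a fixed part of 33.3 h, plus a part going as one over the loading.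
- Each run falls behind its straight line early, and we call that loss a lag. Elapsed time minus product times charge time gives 2.31 h for zeta and 0.331 h for eta.
- We apply the same one-over-loading rule to the flask. Its charge time is 38.5 h, which is 1.16 times the fixed part. Its lag is 1.09 h.
- So our own reckoning gives 49.1% of product at 20 h.
- The forecast, finding the rate “far from proportional to catalyst”, gives −35%, −0.5% and 48%, the last within 44.5% to 51.5%. Its part reacted stands lower than our product figure.
- The flask gives −62.6%, −1.30% and 55.6%.

    free catalyst + left-handed substrate ⇌ catalyst intermediate A (K = 2.70 /M, k = 300 /M/h)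
    gas ⇌ reagent, rate k2*(csat - [reagent]) (kL = 0.650 /h)
    free catalyst + right-handed substrate ⇌ catalyst intermediate B (K = 99.0 /M, k = 380 /M/h)
    reagent + catalyst intermediate B → free catalyst + right-handed product (k = 48.0 /M/h)
    left-handed product ⇌ right-handed product (k = 0.590 /h)
    precatalyst → free catalyst (k = 0.390 /h)
    reagent + catalyst intermediate A → free catalyst + left-handed product (k = 99.0 /M/h)

- At 20 h the flask holds 49.1% of product, and the other 6.5 percentage points of what reacted is bound as catalyst intermediates A and B. At 5 mol%, below both runs, the same rule gives a charge time of 54.2 h and a lag of 7.91 h, hence 22.3% of product. That neighbour flask holds 26.5% of product, and 28.8% has reacted.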